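**Strategy.** The side chain is cut between C9' and C10' (primed locants count outward from ring carbon C5), beside the isolated Z-olefin C8'=C9' that carries only unbranched methylene chains. Acetylene supplies both olefinic carbons: syn-carbocupration by an octylcopper unit forges C9'–C10' and fixes the cis geometry, and the resulting alkenylcuprate is alkylated at C8' by 1-chloro-7-iodoheptane, so three simple components give the whole C17 chain in one flask. Its organocerium derivative is then added to a ketone made from (−)-quinic acid, whose C3/C4 acetonide directs formation of the C5 carbinol and finally departs by β-elimination to unveil the 4-hydroxycyclohex-2-enone ring.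

Key step: step 2

Remark: the ring locants of quinic acid (C1 carries the carboxyl group, C3/C4 the cis-diol, C5 the hydroxyl trans to O4) are kept for all ring intermediates and coincide with the locants of the target ring. 1-Bromo-7-chloroheptane, 1-iodooctane, acetylene and (−)-quinic acid are assumed to be purchasable.

Step 1
Reactants: 1 1-bromo-7-chloroheptane
Product: 2 1-chloro-7-iodoheptane
Conditions: NaI (1.0 equiv), acetone, rt, dark
Reagents that add atoms: sodium iodide, [Na+].[I-]
Why: Finkelstein halide exchange (SN2), in which NaBr precipitates from acetone and the primary bromide exchanges far faster than the primary chloride, so the chloride end should stay intact.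

Step 2
Reactants: 3 1-iodooctane; 4 acetylene; 2 1-chloro-7-iodoheptane
Product: 8 (Z)-1-chloroheptadec-8-ene, via n-octyllithium 5 (not isolated), via lithium di-n-octylcuprate 6 (not isolated), via lithium bis[(Z)-dec-1-enyl]cuprate 7 (not isolated)
Conditions: 3, t-BuLi (2 equiv per 3), Et2O–pentane, −78 °C; CuBr·SMe2 (0.5 equiv per 3), −40 °C; acetylene (1 equiv per 3), −50 to −25 °C; then THF, HMPA, P(OEt)3, 2 (limiting), −40 °C to rt; aq. NH4Cl/NH3
Reagents that add atoms: none
Why: Carbocupration of acetylene followed by alkylation of the alkenylcuprate: the lithium dialkylcuprate 6 adds each octyl group and copper across one molecule of acetylene in a concerted syn fashion, which creates the C9'–C10' bond (octyl CH2 to vinylic CH) and places octyl and copper cis in 7. The closest known reaction type is the carbocupration–alkylation sequence long used for Z-configured insect pheromones; no ring is closed and no stereocentre is formed, the only stereo-element being the olefin geometry, which is fixed by the syn addition and kept because alkenylcopper species are alkylated with retention. The step needs chemoselectivity between the two halogens of 2 and control of the number of acetylene insertions: HMPA and P(OEt)3 activate the cuprate towards the primary iodide while the primary chloride is inert, and acetylene is metered at low temperature so that a second insertion to dienylcopper species should not compete. Compound 2 is used as the limiting component, so one alkenyl group per copper is transferred and the other is lost as dec-1-ene on work-up.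

Step 3
Reactants: 9 (−)-quinic acid
Product: 10 3,4-O-isopropylidenequinic acid 1,5-lactone
Conditions: 2,2-dimethoxypropane, acetone, TsOH·H2O (cat.), reflux
Reagents that add atoms: 2,2-dimethoxypropane, COC(C)(C)OC
Why: Acid-catalysed transketalisation protects the only cis-1,2-diol (C3/C4) as the acetonide while the carboxyl group lactonises onto the cis-disposed C5 hydroxyl, all stereocentres coming unchanged from the chiral pool.

Step 4
Reactants: 10 3,4-O-isopropylidenequinic acid 1,5-lactone
Product: 11 methyl 3,4-O-isopropylidenequinate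
Conditions: NaOMe (cat.), MeOH, 0 °C to rt; AcOH quench
Reagents that add atoms: methanol, CO
Why: Base-catalysed transesterification (methanolysis) should open the strained bicyclic lactone and free the C5 hydroxyl, the acetonide being stable to base.

Step 5
Reactants: 11 methyl 3,4-O-isopropylidenequinate
Product: 12 methyl 5-dehydro-3,4-O-isopropylidenequinate
Conditions: Dess–Martin periodinane, pyridine, CH2Cl2, 0 °C to rt
Reagents that add atoms: none
Why: Dess–Martin oxidation of the only secondary alcohol under buffered, non-basic conditions should give the β-hydroxy ketone without dehydration, the tertiary C1 hydroxyl being inert.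

Step 6
Reactants: 8 (Z)-1-chloroheptadec-8-ene; 12 methyl 5-dehydro-3,4-O-isopropylidenequinate
Product: 15 methyl (1S,3R,4R,5S)-5-[(Z)-heptadec-8-enyl]-1,5-dihydroxy-3,4-(isopropylidenedioxy)cyclohexane-1-carboxylate, via (Z)-heptadec-8-enylmagnesium chloride 13 (not isolated), via (Z)-heptadec-8-enylcerium dichloride 14 (not isolated)
Conditions: 8, Mg, THF, reflux; CeCl3 (anhydrous), THF, −78 °C; then 12 (2.3 equiv of 14 per 12), −78 °C; aq. NH4Cl
Reagents that add atoms: none
Why: Organocerium 1,2-addition, in which the weakly basic reagent should add to the enolisable ketone faster than to the hindered ester and attack the face opposite the cis-fused dioxolane and the C1 oxygen (equatorial attack), so that the new C5 hydroxyl is cis to O4 and C5 is S, one equivalent of 14 being consumed by the free C1 hydroxyl.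

Step 7
Reactants: 15 methyl (1S,3R,4R,5S)-5-[(Z)-heptadec-8-enyl]-1,5-dihydroxy-3,4-(isopropylidenedioxy)cyclohexane-1-carboxylate
Product: 16 (1S,3R,4R,5S)-5-[(Z)-heptadec-8-enyl]-1-(hydroxymethyl)-3,4-(isopropylidenedioxy)cyclohexane-1,5-diol
Conditions: LiAlH4, THF, 0 °C to rt; aq. NaOH work-up
Reagents that add atoms: none
Why: Hydride reduction of the ester to the primary alcohol sets up a vicinal diol at C1, while the isolated alkene, the acetonide and the tertiary alcohols are inert to LiAlH4.

Step 8
Reactants: 16 (1S,3R,4R,5S)-5-[(Z)-heptadec-8-enyl]-1-(hydroxymethyl)-3,4-(isopropylidenedioxy)cyclohexane-1,5-diol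
Product: 17 (3R,4R,5S)-5-[(Z)-heptadec-8-enyl]-5-hydroxy-3,4-(isopropylidenedioxy)cyclohexan-1-one
Conditions: NaIO4, THF–H2O (pH 7 phosphate buffer), 0 °C
Reagents that add atoms: none
Why: Malaprade glycol cleavage should cut the only free vicinal diol (C1 carbinol and CH2OH), excising the former carboxyl carbon as formaldehyde and leaving the C1 ketone, whereas the C4/C5 oxygens cannot react because O4 is tied in the acetonide.

Step 9
Reactants: 17 (3R,4R,5S)-5-[(Z)-heptadec-8-enyl]-5-hydroxy-3,4-(isopropylidenedioxy)cyclohexan-1-one
Product: 18 (4R,5S)-5-[(Z)-heptadec-8-enyl]-4,5-dihydroxycyclohex-2-en-1-one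
Conditions: DBU (0.2 equiv), CH2Cl2, 0 °C; pH 7 buffer quench
Reagents that add atoms: none
Why: E1cB β-elimination, in which enolisation towards C2 expels the C3 acetonide oxygen and the hemiketal left on O4 collapses with loss of acetone, should give the C2=C3 enone and the free C4 hydroxyl in one operation, the tertiary C5 hydroxyl being a far poorer leaving group and both stereocentres (C4 R, C5 S) remaining untouched.

**Compound list**

1 | 1-bromo-7-chloroheptane | ClCCCCCCCBr | starting material
2 | 1-chloro-7-iodoheptane | ClCCCCCCCI | intermediate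
3 | 1-iodooctane | CCCCCCCCI | starting material
4 | acetylene (ethyne) | C#C | starting material
5 | n-octyllithium | [Li]CCCCCCCC | intermediate
6 | lithium di-n-octylcuprate | [Li+].CCCCCCCC[Cu-]CCCCCCCC | intermediate
7 | lithium bis[(Z)-dec-1-enyl]cuprate | [Li+].CCCCCCCC/C=C\[Cu-]/C=C\CCCCCCCC | intermediate
8 | (Z)-1-chloroheptadec-8-ene | ClCCCCCCC/C=C\CCCCCCCC | intermediate
9 | (−)-quinic acid (1-OH, 3-OH and 4-OH on one face, 5-OH and CO2H on the other) | O=C(O)[C@]1(O)C[C@@H](O)[C@@H](O)[C@H](O)C1 | starting material
10 | 3,4-O-isopropylidenequinic acid 1,5-lactone (acetonide on the cis C3/C4 diol, lactone from the carboxyl group to O5) | O=C2[C@]1(O)C[C@@H](O3)[C@@H](OC3(C)C)[C@H](O2)C1 | intermediate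
11 | methyl 3,4-O-isopropylidenequinate, methyl (1R,3R,4S,5R)-1,5-dihydroxy-3,4-(isopropylidenedioxy)cyclohexane-1-carboxylate | COC(=O)[C@]1(O)C[C@@H](O2)[C@@H](OC2(C)C)[C@H](O)C1 | intermediate
12 | methyl 5-dehydro-3,4-O-isopropylidenequinate, methyl (1S,3R,4R)-1-hydroxy-3,4-(isopropylidenedioxy)-5-oxocyclohexane-1-carboxylate | COC(=O)[C@]1(O)C[C@@H](O2)[C@@H](OC2(C)C)C(=O)C1 | intermediate
13 | (Z)-heptadec-8-enylmagnesium chloride | CCCCCCCC/C=C\CCCCCCC[Mg]Cl | intermediate
14 | (Z)-heptadec-8-enylcerium dichloride | CCCCCCCC/C=C\CCCCCCC[Ce](Cl)Cl | intermediate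
15 | methyl (1S,3R,4R,5S)-5-[(Z)-heptadec-8-enyl]-1,5-dihydroxy-3,4-(isopropylidenedioxy)cyclohexane-1-carboxylate (C5 hydroxyl cis to O4) | COC(=O)[C@]1(O)C[C@@H](O2)[C@@H](OC2(C)C)[C@](O)(CCCCCCC/C=C\CCCCCCCC)C1 | intermediate
16 | (1S,3R,4R,5S)-5-[(Z)-heptadec-8-enyl]-1-(hydroxymethyl)-3,4-(isopropylidenedioxy)cyclohexane-1,5-diol | OC[C@]1(O)C[C@@H](O2)[C@@H](OC2(C)C)[C@](O)(CCCCCCC/C=C\CCCCCCCC)C1 | intermediate
17 | (3R,4R,5S)-5-[(Z)-heptadec-8-enyl]-5-hydroxy-3,4-(isopropylidenedioxy)cyclohexan-1-one | O=C1C[C@@H](O2)[C@@H](OC2(C)C)[C@](O)(CCCCCCC/C=C\CCCCCCCC)C1 | intermediate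
18 | (4R,5S)-5-[(Z)-heptadec-8-enyl]-4,5-dihydroxycyclohex-2-en-1-one (cis-diol) | CCCCCCCC/C=C\CCCCCCC[C@]1(O)CC(=O)C=C[C@H]1O | target

**Step count.** Total: 9 steps. Longest linear sequence: 7 steps (steps 3 to 9, from quinic acid); the chain branch (steps 1 and 2) joins at step 6.

**Steps most likely to fail and their fallbacks**

Step 6. The organometallic may be lost to the free C1 hydroxyl, the resulting alkoxide may deliver the chain to the wrong face, and attack at the ester or base-induced dehydration of the β-hydroxy ketone may compete. The fallback sets out from 12 and blocks the hydroxyl first: N-(trimethylsilyl)imidazole should give methyl 5-dehydro-3,4-O-isopropylidene-1-O-(trimethylsilyl)quinate F3. The Grignard reagent 13 with LaCl3·2LiCl in THF at 0 °C, in place of the organocerium, should then add from the face opposite the acetonide and the silyl ether to give methyl (1S,3R,4R,5S)-5-[(Z)-heptadec-8-enyl]-5-hydroxy-3,4-(isopropylidenedioxy)-1-(trimethylsilyloxy)cyclohexane-1-carboxylate F4. K2CO3 in MeOH should remove the silyl group and return to 15.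

Step 9. Retro-aldol cleavage or dehydration at the free tertiary β-hydroxyl may compete with expulsion of the acetonide oxygen, and the product may eliminate further towards an aromatic hydroquinone. The fallback sets out from 17 and masks the hydroxyl: TESOTf and 2,6-lutidine at −78 °C should give (3R,4R,5S)-5-[(Z)-heptadec-8-enyl]-3,4-(isopropylidenedioxy)-5-(triethylsilyloxy)cyclohexan-1-one F5. DBU should then eliminate only the acetonide oxygen to give (4R,5S)-5-[(Z)-heptadec-8-enyl]-4-hydroxy-5-(triethylsilyloxy)cyclohex-2-en-1-one F6, and HF·pyridine in THF at 0 °C should return to 18.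

Step 2. Alkylation of the alkenylcuprate may stall, or a second acetylene insertion may give dienyl by-products. The fallback sets out from 2 and makes the same C9'–C10' bond as a C(sp)–C(sp3) bond: lithium acetylide–ethylenediamine complex in DMSO should displace the iodide selectively to give 9-chloronon-1-yne F1. Deprotonation with n-BuLi (THF–DMPU, −78 °C) and alkylation with 1-iodooctane 3 should give 1-chloroheptadec-8-yne F2. Semi-hydrogenation with H2 over Pd on CaCO3 poisoned with Pb(OAc)2 and quinoline should return to 8 with the Z geometry.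

**Further compounds**

F1 | step 2 | 9-chloronon-1-yne | ClCCCCCCCC#C
F2 | step 2 | 1-chloroheptadec-8-yne | ClCCCCCCCC#CCCCCCCCC
F3 | step 6 | methyl 5-dehydro-3,4-O-isopropylidene-1-O-(trimethylsilyl)quinate | COC(=O)[C@]1(O[Si](C)(C)C)C[C@@H](O2)[C@@H](OC2(C)C)C(=O)C1
F4 | step 6 | methyl (1S,3R,4R,5S)-5-[(Z)-heptadec-8-enyl]-5-hydroxy-3,4-(isopropylidenedioxy)-1-(trimethylsilyloxy)cyclohexane-1-carboxylate | COC(=O)[C@]1(O[Si](C)(C)C)C[C@@H](O2)[C@@H](OC2(C)C)[C@](O)(CCCCCCC/C=C\CCCCCCCC)C1
F5 | step 9 | (3R,4R,5S)-5-[(Z)-heptadec-8-enyl]-3,4-(isopropylidenedioxy)-5-(triethylsilyloxy)cyclohexan-1-one | O=C1C[C@@H](O2)[C@@H](OC2(C)C)[C@](O[Si](CC)(CC)CC)(CCCCCCC/C=C\CCCCCCCC)C1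
F6 | step 9 | (4R,5S)-5-[(Z)-heptadec-8-enyl]-4-hydroxy-5-(triethylsilyloxy)cyclohex-2-en-1-one | O=C1C=C[C@@H](O)[C@](O[Si](CC)(CC)CC)(CCCCCCC/C=C\CCCCCCCC)C1
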